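**Assumption:** the target, 5-hydroxy-2-pentadecyl-4H-chromen-4-one, has no stereocentre and no stereogenic double bond, so no enantiocontrol is needed and the route gives the compound exactly as drawn.

**Retrosynthetic overview**
1. The pyranone ring is the only ring made, and it is made last: C2–O1 bond formation and dehydration of the 1-(2,6-dihydroxyphenyl)-1,3-diketone 5.
2. Diketone 5 is cut at the CH2–C(=O)alkyl bond (Claisen disconnection) into the enolate of 2',6'-dihydroxyacetophenone 1 and hexadecanoyl chloride 2.
3. The benzene ring and the C16 chain are bought; the symmetry of 1 removes any regiochemical question in the ring closure.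

**Route**

Step 1
Reactants: 1 2',6'-dihydroxyacetophenone; 2 hexadecanoyl chloride (palmitoyl chloride)
Product: 5 1-(2,6-dihydroxyphenyl)octadecane-1,3-dione, via trilithium trianion 3 (not isolated), via trilithium diketonate 4 (not isolated)
Conditions: LiN(SiMe3)2 (4.2 equiv), THF, −78 °C to −10 °C, 2 h; then 2 (1.0 equiv), −78 °C to rt, 4 h; then 1 M HCl, 0 °C
Reagents that add atoms: none
Why: Claisen-type C-acylation by the polyanion method: in the fully deprotonated trianion 3 the lithium enolate carbon is far more nucleophilic than the two lithium phenoxides, so the acid chloride is attacked at carbon, and the fourth equivalent of base absorbs the acidic proton of the diketone product as 4, which stops proton transfer back to unreacted 3; no stereocentre is formed.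

Step 2
Reactants: 5 1-(2,6-dihydroxyphenyl)octadecane-1,3-dione
Product: 7 5-hydroxy-2-pentadecyl-4H-chromen-4-one, via cyclic hemiketal 6 (not isolated)
Conditions: conc. H2SO4 (cat., 0.5 vol%), AcOH, 95–100 °C, 1 h
Reagents that add atoms: none
Why: Acid-catalysed cyclodehydration (the ring-closing stage of the Baker–Venkataraman chromone synthesis): either of the two equivalent phenols adds to the alkyl ketone to give the racemic hemiketal 6, whose loss of water gives the conjugated pyranone and erases that transient stereocentre, while the other phenol stays free as the hydrogen-bonded 5-OH.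

**Compound list**
1 | 2',6'-dihydroxyacetophenone [1-(2,6-dihydroxyphenyl)ethan-1-one] | CC(=O)c1c(O)cccc1O | starting material
2 | hexadecanoyl chloride (palmitoyl chloride) | CCCCCCCCCCCCCCCC(=O)Cl | starting material
3 | trilithium trianion of 1 (lithium enolate and two lithium phenoxides) | [Li+].[Li+].[Li+].C=C([O-])c1c([O-])cccc1[O-] | intermediate (not isolated)
4 | trilithium salt of 5 (lithium diketonate and two lithium phenoxides) | CCCCCCCCCCCCCCCC(=O)[CH-]C(=O)c1c([O-])cccc1[O-].[Li+].[Li+].[Li+] | intermediate (not isolated)
5 | 1-(2,6-dihydroxyphenyl)octadecane-1,3-dione | CCCCCCCCCCCCCCCC(=O)CC(=O)c1c(O)cccc1O | intermediate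
6 | 2,5-dihydroxy-2-pentadecylchroman-4-one (racemic hemiketal) | CCCCCCCCCCCCCCCC1(O)CC(=O)c2c(O)cccc2O1 | intermediate (not isolated)
7 | 5-hydroxy-2-pentadecyl-4H-chromen-4-one (CNP0279243.0) | CCCCCCCCCCCCCCCc1cc(=O)c2c(O)cccc2o1 | target

**Step count and risk**
Total step count: 2. Longest linear sequence: 2 steps (1 → 5 → 7).

The route has only two steps, so both are ranked and there is no third step to name.

Most likely to fail, step 1. The enolisable acid chloride 2 may be turned into a ketene by the excess amide base, or O-acylation and double acylation may compete with C-acylation. The fallback replaces the intermolecular C-acylation by an intramolecular acyl shift. It sets out from 1 and comes back at 5. Both phenols of 1 are esterified with 2 (2.2 equiv, pyridine, cat. DMAP, CH2Cl2, 0 °C to rt) to give 2-acetyl-1,3-phenylene dihexadecanoate F1. KOtBu (2.5 equiv, THF, 0 °C to rt) then drives a Baker–Venkataraman O-to-C acyl migration to 3-hydroxy-2-(3-oxooctadecanoyl)phenyl hexadecanoate F2. The remaining aryl ester is saponified in the same flask (aq. KOH, MeOH, rt; then HCl) to give 5.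

Second, step 2. This is low risk, but hot acid could cause retro-Claisen cleavage of 5 or stall at the hemiketal. The fallback forms the O1–C2 bond by conjugate addition rather than by ketalisation and dehydration, and adjusts the oxidation level afterwards. It sets out from 1 and comes back at 7. Compound 1 is condensed with commercial hexadecanal (CCCCCCCCCCCCCCCC=O; pyrrolidine, EtOH, reflux) in a Kabbe-type aldol condensation and oxa-Michael ring closure to racemic 5-hydroxy-2-pentadecylchroman-4-one F3. F3 is dehydrogenated (I2 cat., DMSO, 130 °C) to 7, which removes the C2 stereocentre.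

**Further compounds**
F1 | step 1 | 2-acetyl-1,3-phenylene dihexadecanoate | CCCCCCCCCCCCCCCC(=O)Oc1cccc(OC(=O)CCCCCCCCCCCCCCC)c1C(C)=O
F2 | step 1 | 3-hydroxy-2-(3-oxooctadecanoyl)phenyl hexadecanoate | CCCCCCCCCCCCCCCC(=O)CC(=O)c1c(O)cccc1OC(=O)CCCCCCCCCCCCCCC
F3 | step 2 | 5-hydroxy-2-pentadecylchroman-4-one (racemic) | CCCCCCCCCCCCCCCC1CC(=O)c2c(O)cccc2O1
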